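The pyranone ring (O1, C2–C6; aryl at C2) is disconnected at C2–C3. C2 sits between ring oxygen O1 and the electron-rich guaiacyl ring. In an open-chain 4-benzyloxy-3-methoxybenzyl ether its C–H bond is therefore the most easily oxidised one in the molecule. DDQ removes it as hydride, and the (E)-oxocarbenium ion is trapped by a pendant enol acetate. This one operation forms C2–C3, closes the ring, sets C2 cis to C6 and unveils the C4 ketone. The precursor looks like a routinely protected acyclic diol; its "protecting group" becomes C2 and the aryl ring of the target. C1' comes from O-benzyl-L-tyrosine, C6 from a catalyst-controlled propargylation, and one hydrogenolysis ends the route.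

Key step: step 8

Numbering used below: pyranone ring O1, C2 (aryl-bearing), C3, C4 (C=O), C5, C6; side chain C1' (carbinol carbon) and C2' (benzylic CH2).
Assumption: O-benzyl-L-tyrosine, allenylboronic acid pinacol ester, 4-benzyloxy-3-methoxybenzyl alcohol and (R)-TRIP are taken as catalogue chemicals.

Step 1
Reactants: 1 O-benzyl-L-tyrosine
Product: 3 (S)-3-[4-(benzyloxy)phenyl]-2-hydroxypropanoic acid, via alpha-lactone 2 (not isolated)
Conditions: NaNO2, 1 M aq. H2SO4, 1,4-dioxane, 0 °C to rt
Reagents that add atoms: water, O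
Why: Diazotisation of an α-amino acid goes with net retention, because the neighbouring carboxylate expels N2 with inversion to give alpha-lactone 2 and water opens this ring with a second inversion, so the (S) centre of 1 becomes C1' of the target unchanged.

Step 2
Reactants: 3 (S)-3-[4-(benzyloxy)phenyl]-2-hydroxypropanoic acid
Product: 4 benzyl (S)-2-(benzyloxy)-3-[4-(benzyloxy)phenyl]propanoate
Conditions: BnBr (3 equiv), Ag2O (2 equiv), 4 Å MS, CH2Cl2, rt, dark
Reagents that add atoms: benzyl bromide, BrCc1ccccc1
Why: Ag2O-promoted O-benzylation (a Williamson-type alkylation under essentially neutral conditions) converts the carboxylic acid and the α-hydroxy group in one operation without enolising the α-alkoxy ester, so the stereocentre is kept.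

Step 3
Reactants: 4 benzyl (S)-2-(benzyloxy)-3-[4-(benzyloxy)phenyl]propanoate
Product: 5 (S)-2-(benzyloxy)-3-[4-(benzyloxy)phenyl]propanal
Conditions: iBu2AlH (1.1 equiv), toluene, −78 °C; MeOH, then aq. potassium sodium tartrate
Reagents that add atoms: none
Why: Partial reduction of an α-alkoxy ester with one equivalent of iBu2AlH at −78 °C is a standard route to the aldehyde, no base is present that could epimerise the α-centre, and 5 is used at once without chromatography.

Step 4
Reactants: 5 (S)-2-(benzyloxy)-3-[4-(benzyloxy)phenyl]propanal; 6 allenylboronic acid pinacol ester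
Product: 7 (2S,3R)-2-(benzyloxy)-1-[4-(benzyloxy)phenyl]hex-5-yn-3-ol
Conditions: (R)-TRIP [(R)-3,3'-bis(2,4,6-triisopropylphenyl)-1,1'-binaphthyl-2,2'-diyl hydrogen phosphate] (10 mol %), 4 Å MS, toluene, −20 °C; aqueous work-up
Reagents that add atoms: none
Why: Chiral phosphoric acid catalysed propargylation with an allenylboronate passes through a closed six-membered SE2' transition state in which (R)-TRIP exposes the Re face of the aldehyde, the same face that the Felkin–Anh model favours for an α-alkoxy aldehyde and a non-chelating boron reagent, so the matched pair should set the new carbinol centre (future C6) as (R) and anti to C1'.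

Step 5
Reactants: 8 4-(benzyloxy)-3-methoxybenzyl alcohol
Product: 9 4-(benzyloxy)-3-methoxybenzyl chloride
Conditions: SOCl2, CH2Cl2, 0 °C
Reagents that add atoms: thionyl chloride, O=S(Cl)Cl
Why: Chlorodehydroxylation of an electron-rich benzylic alcohol with SOCl2 is fast at 0 °C and the labile chloride is used crude after evaporation.

Step 6
Reactants: 7 (2S,3R)-2-(benzyloxy)-1-[4-(benzyloxy)phenyl]hex-5-yn-3-ol; 9 4-(benzyloxy)-3-methoxybenzyl chloride
Product: 10 1-(benzyloxy)-4-({[(2S,3R)-2-(benzyloxy)-1-[4-(benzyloxy)phenyl]hex-5-yn-3-yl]oxy}methyl)-2-methoxybenzene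
Conditions: NaH (1.1 equiv), DMF, 0 °C; then 9, 0 °C to rt
Reagents that add atoms: none
Why: Williamson ether synthesis, in which the O–H (far more acidic than the alkyne C–H) is deprotonated and displaces chloride from the reactive benzylic halide by SN2, while no bond to a stereocentre is made or broken and the neighbouring benzyl ether cannot migrate.

Step 7
Reactants: 10 1-(benzyloxy)-4-({[(2S,3R)-2-(benzyloxy)-1-[4-(benzyloxy)phenyl]hex-5-yn-3-yl]oxy}methyl)-2-methoxybenzene
Product: 11 (4R,5S)-5-(benzyloxy)-4-{[4-(benzyloxy)-3-methoxybenzyl]oxy}-6-[4-(benzyloxy)phenyl]hex-1-en-2-yl acetate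
Conditions: [RuCl2(p-cymene)]2 (2 mol %), P(2-furyl)3 (4 mol %), Na2CO3 (8 mol %), AcOH (3 equiv), toluene, 80 °C
Reagents that add atoms: acetic acid, CC(=O)O
Why: Ruthenium-catalysed Markovnikov hydroacyloxylation of a terminal alkyne places the acetate oxygen on the internal carbon and gives the 2-acetoxy-1-alkene, a bench-stable acetone-enolate equivalent, under conditions that leave ethers and stereocentres untouched.

Step 8
Reactants: 11 (4R,5S)-5-(benzyloxy)-4-{[4-(benzyloxy)-3-methoxybenzyl]oxy}-6-[4-(benzyloxy)phenyl]hex-1-en-2-yl acetate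
Product: 13 (2S,6R)-2-[4-(benzyloxy)-3-methoxyphenyl]-6-{(1S)-1-(benzyloxy)-2-[4-(benzyloxy)phenyl]ethyl}tetrahydro-4H-pyran-4-one, via oxocarbenium ion 12 (not isolated)
Conditions: DDQ (1.5 equiv), 2,6-dichloropyridine (3 equiv), 4 Å MS, ClCH2CH2Cl, 0 °C to rt; aq. NaHCO3
Reagents that add atoms: none
Why: DDQ removes a hydride equivalent (electron transfer from the dialkoxyarene followed by hydrogen-atom abstraction) from the ArCH2–O group of 11, and the carbon of the resulting (E)-oxocarbenium ion 12 is attacked by the terminal CH2 of the enol acetate, after which loss of the acetyl group to the reduced quinone or the pyridine base leaves the C4 ketone. The closest known reaction type is the DDQ-mediated oxidative C–H cleavage of 4-methoxybenzyl and 3,4-dimethoxybenzyl ethers with intramolecular capture by an enol acetate, an oxidative entry into the Prins-type oxocarbenium cyclisation that is established for 2,6-cis-tetrahydropyran-4-ones. The single ring is closed in the 6-(enolendo)-endo-trig mode. The new stereocentre C2 is controlled by C6 through a chair transition state in which the C6 side chain is equatorial and the aryl group of the (E)-oxocarbenium ion is pseudo-equatorial, so that the hydrogens on C2 and C6 become cis-diaxial and C2 is (S). The step needs site selectivity among five benzylic CH2 groups, and this is secured by the 3,4-dioxygenated ring, which has the lowest oxidation potential and whose benzylic C–H is also α to oxygen, whereas the three PhCH2–O groups and C2' next to the mono-oxygenated ring are oxidised much more slowly. A second oxidation of 13 is held back by the electron-withdrawing ketone, and molecular sieves together with the weak base 2,6-dichloropyridine suppress hydrolysis of 12 and acid-induced loss of the enol acetate.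

Step 9
Reactants: 13 (2S,6R)-2-[4-(benzyloxy)-3-methoxyphenyl]-6-{(1S)-1-(benzyloxy)-2-[4-(benzyloxy)phenyl]ethyl}tetrahydro-4H-pyran-4-one
Product: 14 (2S,6R)-2-(4-hydroxy-3-methoxyphenyl)-6-[(1S)-1-hydroxy-2-(4-hydroxyphenyl)ethyl]tetrahydro-4H-pyran-4-one (CNP0222055.1)
Conditions: H2 (1 atm), 10% Pd/C, EtOAc–EtOH, rt
Reagents that add atoms: none
Why: Catalytic hydrogenolysis removes all three O-benzyl groups under neutral conditions, in which the β-alkoxy ketone cannot epimerise by retro-oxa-Michael opening, and the exocyclic benzyl ethers are cleaved faster than the ring C2–O1 bond, so the reaction is stopped after the uptake of three equivalents of H2.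

Compound list
1 | O-benzyl-L-tyrosine | N[C@@H](Cc1ccc(OCc2ccccc2)cc1)C(=O)O | starting material
2 | (R)-3-[4-(benzyloxy)benzyl]oxiran-2-one (alpha-lactone) | O=C1O[C@@H]1Cc1ccc(OCc2ccccc2)cc1 | intermediate
3 | (S)-3-[4-(benzyloxy)phenyl]-2-hydroxypropanoic acid | O[C@@H](Cc1ccc(OCc2ccccc2)cc1)C(=O)O | intermediate
4 | benzyl (S)-2-(benzyloxy)-3-[4-(benzyloxy)phenyl]propanoate | O=C(OCc1ccccc1)[C@H](Cc1ccc(OCc2ccccc2)cc1)OCc1ccccc1 | intermediate
5 | (S)-2-(benzyloxy)-3-[4-(benzyloxy)phenyl]propanal | O=C[C@H](Cc1ccc(OCc2ccccc2)cc1)OCc1ccccc1 | intermediate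
6 | allenylboronic acid pinacol ester | C=C=CB1OC(C)(C)C(C)(C)O1 | starting material
7 | (2S,3R)-2-(benzyloxy)-1-[4-(benzyloxy)phenyl]hex-5-yn-3-ol | C#CC[C@H]([C@@H](OCc1ccccc1)Cc1ccc(OCc2ccccc2)cc1)O | intermediate
8 | 4-(benzyloxy)-3-methoxybenzyl alcohol | COc1cc(CO)ccc1OCc1ccccc1 | starting material
9 | 4-(benzyloxy)-3-methoxybenzyl chloride | COc1cc(CCl)ccc1OCc1ccccc1 | intermediate
10 | 1-(benzyloxy)-4-({[(2S,3R)-2-(benzyloxy)-1-[4-(benzyloxy)phenyl]hex-5-yn-3-yl]oxy}methyl)-2-methoxybenzene | C#CC[C@H]([C@@H](OCc1ccccc1)Cc1ccc(OCc2ccccc2)cc1)OCc1ccc(OCc2ccccc2)c(OC)c1 | intermediate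
11 | (4R,5S)-5-(benzyloxy)-4-{[4-(benzyloxy)-3-methoxybenzyl]oxy}-6-[4-(benzyloxy)phenyl]hex-1-en-2-yl acetate | CC(=O)OC(=C)C[C@H]([C@@H](OCc1ccccc1)Cc1ccc(OCc2ccccc2)cc1)OCc1ccc(OCc2ccccc2)c(OC)c1 | intermediate
12 | (E)-oxocarbenium ion formed from 11 by loss of hydride at the ArCH2–O carbon | CC(=O)OC(=C)C[C@H]([C@@H](OCc1ccccc1)Cc1ccc(OCc2ccccc2)cc1)/[O+]=C/c1ccc(OCc2ccccc2)c(OC)c1 | intermediate
13 | (2S,6R)-2-[4-(benzyloxy)-3-methoxyphenyl]-6-{(1S)-1-(benzyloxy)-2-[4-(benzyloxy)phenyl]ethyl}tetrahydro-4H-pyran-4-one | COc1cc([C@@H]2CC(=O)C[C@H]([C@@H](OCc3ccccc3)Cc3ccc(OCc4ccccc4)cc3)O2)ccc1OCc1ccccc1 | intermediate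
14 | (2S,6R)-2-(4-hydroxy-3-methoxyphenyl)-6-[(1S)-1-hydroxy-2-(4-hydroxyphenyl)ethyl]tetrahydro-4H-pyran-4-one | COc1cc([C@@H]2CC(=O)C[C@H]([C@@H](O)Cc3ccc(O)cc3)O2)ccc1O | target

Total step count: 9. Longest linear sequence: 8 steps (steps 1–4 and 6–9); step 5 is a one-step branch.

Steps most likely to fail

Step 8.
- What may go wrong: capture of the oxocarbenium ion by adventitious water (plain loss of the benzylic ether), participation of the neighbouring C1' benzyloxy oxygen, or further oxidation of the electron-rich product.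
- Fallback: the same oxocarbenium ion is reached by condensation instead of oxidation, and the same C2–C3 bond closes the ring.
- It sets out from aldehyde 5. (R)-TRIP-catalysed allylboration with allylboronic acid pinacol ester should give the anti homoallylic alcohol (2S,3R)-2-(benzyloxy)-1-[4-(benzyloxy)phenyl]hex-5-en-3-ol F1.
- Prins cyclisation of this alcohol with commercial 4-benzyloxy-3-methoxybenzaldehyde (CF3CO2H, CH2Cl2, 0 °C) should give the all-cis pyran-4-yl trifluoroacetate F2.
- K2CO3 in MeOH should release the all-cis pyran-4-ol F3, and oxidation with Dess–Martin periodinane comes back to the route at 13.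

Step 4.
- What may go wrong: poor facial selectivity if the uncatalysed background reaction competes on this hindered α-alkoxy aldehyde, or slow epimerisation of 5 during a long reaction.
- Fallback: chelation is used instead of being avoided, and the carbinol centre is then inverted.
- It sets out from 5. Addition of allenyltributylstannane under MgBr2·OEt2 chelation control (CH2Cl2, −20 °C) should give the syn homopropargylic alcohol F4.
- Mitsunobu reaction with 4-nitrobenzoic acid (PPh3, DIAD, THF) should give the inverted anti 4-nitrobenzoate F5, and K2CO3 in MeOH comes back to the route at 7.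

Step 9.
- What may go wrong: hydrogenolytic opening of the ring C2–O1 bond, or partial reduction of the ketone, during the longer exposure that the secondary benzyl ether needs.
- Fallback: the deprotection is split into a short reductive stage and a non-reductive stage.
- It sets out from 13. Brief transfer hydrogenolysis (10% Pd/C, 1,4-cyclohexadiene, EtOH) should remove only the two aryl benzyl ethers and give the C1'-O-benzyl bisphenol F6.
- BCl3 with pentamethylbenzene as cation scavenger (CH2Cl2, −78 °C) then cleaves the remaining ether and comes back to the route at 14.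

Further compounds
F1 | step 8 | (2S,3R)-2-(benzyloxy)-1-[4-(benzyloxy)phenyl]hex-5-en-3-ol | C=CC[C@H]([C@@H](OCc1ccccc1)Cc1ccc(OCc2ccccc2)cc1)O
F2 | step 8 | (2S,4S,6R)-2-[4-(benzyloxy)-3-methoxyphenyl]-6-{(1S)-1-(benzyloxy)-2-[4-(benzyloxy)phenyl]ethyl}tetrahydro-2H-pyran-4-yl trifluoroacetate | COc1cc([C@@H]2C[C@H](OC(=O)C(F)(F)F)C[C@H]([C@@H](OCc3ccccc3)Cc3ccc(OCc4ccccc4)cc3)O2)ccc1OCc1ccccc1
F3 | step 8 | (2S,4S,6R)-2-[4-(benzyloxy)-3-methoxyphenyl]-6-{(1S)-1-(benzyloxy)-2-[4-(benzyloxy)phenyl]ethyl}tetrahydro-2H-pyran-4-ol | COc1cc([C@@H]2C[C@H](O)C[C@H]([C@@H](OCc3ccccc3)Cc3ccc(OCc4ccccc4)cc3)O2)ccc1OCc1ccccc1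
F4 | step 4 | (2S,3S)-2-(benzyloxy)-1-[4-(benzyloxy)phenyl]hex-5-yn-3-ol | C#CC[C@@H]([C@@H](OCc1ccccc1)Cc1ccc(OCc2ccccc2)cc1)O
F5 | step 4 | (2S,3R)-2-(benzyloxy)-1-[4-(benzyloxy)phenyl]hex-5-yn-3-yl 4-nitrobenzoate | C#CC[C@H]([C@@H](OCc1ccccc1)Cc1ccc(OCc2ccccc2)cc1)OC(=O)c1ccc([N+](=O)[O-])cc1
F6 | step 9 | (2S,6R)-6-[(1S)-1-(benzyloxy)-2-(4-hydroxyphenyl)ethyl]-2-(4-hydroxy-3-methoxyphenyl)tetrahydro-4H-pyran-4-one | COc1cc([C@@H]2CC(=O)C[C@H]([C@@H](OCc3ccccc3)Cc3ccc(O)cc3)O2)ccc1O
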